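**Retrosynthetic overview**
- The quinone C4=O is made last, by aerobic para-oxygenation of a 2-methoxy-6-alkenylphenol (a C–O bond).
- The C11–Cl bond and the E geometry come from chloride capture of an α-aryl vinyl cation, generated from the enol triflate of a C11 aryl ketone.
- The C11=O of that ketone comes from decarboxylative oxygenation of an α-aryl homodrimanic acid. This C–O bond formation is the pivot: it removes the surplus carbon of sclareolide.
- The C11–aryl bond comes from Pd α-arylation of the homodrimanic acid with O-silylated 6-bromoguaiacol; the acid comes from (+)-sclareolide by reductive C8–O opening, which sets 8β-CH3.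
- Ring order: rings A and B are taken intact from sclareolide (no carbocycle is built), the lactone ring is opened first, and the quinone ring is unmasked last from the guaiacol ring.

Assumption and convention: 2-bromo-6-methoxyphenol is bought as a catalogue phenol; drimane numbering is used (C8 bears the secondary methyl, C9 the side chain, C10 the angular methyl, C11 is the carbon on C9, C12 the carboxyl carbon); β is the face of the C10 methyl.

**Step 1**
Reactants: 1 (+)-sclareolide
Product: 2 (8αH)-homodrimanic acid: 2-[(1S,2S,4aS,8aR)-2,5,5,8a-tetramethyldecahydronaphthalen-1-yl]acetic acid (5α-H/8β-CH3/9α-H/10β-CH3)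
Conditions: Et3SiH (3 equiv), CF3SO3H (1.5 equiv), CH2Cl2, −20 → 0 °C; aq. work-up
Reagents that add atoms: none
Why: Proposed new method: CF3SO3H ionises the tertiary C8–O bond of the lactone by alkyl–oxygen fission (the same reversible ionisation that epimerises sclareolide at C8 in strong acid) and Et3SiH traps the C8 cation irreversibly from the α (equatorial) side because axial β-approach is blocked by the syn-axial C10 methyl, which sets 8α-H/8β-CH3 (8S) and frees the acid, with low temperature and excess silane used to outrun hydride and methyl shifts; the closest known reaction type is Kursanov–Parnes ionic hydrogenation of tertiary alcohols and alkenes, not yet shown for reductive opening of a tertiary alkyl γ-lactone.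

**Step 2**
Reactants: 3 2-bromo-6-methoxyphenol
Product: 4 (2-bromo-6-methoxyphenoxy)triisopropylsilane
Conditions: i-Pr3SiCl, imidazole, DMAP (cat.), DMF, 50 °C
Reagents that add atoms: chlorotriisopropylsilane, CC(C)[Si](Cl)(C(C)C)C(C)C
Why: Standard silyl ether formation on a phenol; the triisopropylsilyl group survives amide base, palladium, photoredox oxidation and triflic anhydride and, unlike an acetal-type group, carries no oxygen that could trap the later vinyl cation in a six-membered ring.

**Step 3**
Reactants: 2 (8αH)-homodrimanic acid; 4 (2-bromo-6-methoxyphenoxy)triisopropylsilane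
Product: 7 2-[3-methoxy-2-(triisopropylsilyloxy)phenyl] derivative of acid 2 (aryl on C11; C11 epimer mixture; decalin unchanged), via disilyl ketene acetal 5 (not isolated), via trimethylsilyl ester 6 (not isolated)
Conditions: LiN(SiMe3)2 (2.3 equiv), Me3SiCl (2.3 equiv), THF, −78 °C → rt; then 4, Pd(dba)2 (5 mol %), P(t-Bu)3 (10 mol %), ZnF2 (0.5 equiv), DMF, 80 °C; aq. HCl work-up
Reagents that add atoms: chlorotrimethylsilane, C[Si](C)(C)Cl (its silyl groups sit only in 5 and 6 and are lost on work-up)
Why: Palladium-catalysed α-arylation of a carboxylic acid through its in situ disilyl ketene acetal (Hartwig-type enolate arylation with zerovalent palladium, P(t-Bu)3 and ZnF2 activation) joins C11 to the arene; the bulky C9 neighbour stops the reaction at mono-arylation and the new C11 centre needs no control because it becomes sp2 two steps later.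

**Step 4**
Reactants: 7 α-aryl homodrimanic acid
Product: 8 [3-methoxy-2-(triisopropylsilyloxy)phenyl][(1S,2S,4aS,8aS)-2,5,5,8a-tetramethyldecahydronaphthalen-1-yl]methanone (11-aryl-8αH-driman-11-one)
Conditions: 9-mesityl-10-methylacridinium tetrafluoroborate (5 mol %), O2 (1 atm), 2,6-lutidine (0.2 equiv), MeCN, blue LEDs, rt
Reagents that add atoms: dioxygen, O=O
Why: Acridinium-photocatalysed aerobic decarboxylative oxygenation (the reaction that turns 2-arylpropionic acids into aryl methyl ketones): one-electron oxidation of the carboxylate expels CO2, the benzylic C11 radical is trapped by O2 and the hydroperoxide collapses to the ketone, so this C–O bond formation removes sclareolide's surplus carbon and installs the C11 carbonyl while 9α-H keeps its favoured equatorial-acyl arrangement.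

**Step 5**
Reactants: 8 aryl ketone
Product: 10 triisopropyl{2-[(E)-chloro[(2S,4aS,8aS)-2,5,5,8a-tetramethyloctahydronaphthalen-1(2H)-ylidene]methyl]-6-methoxyphenoxy}silane, via enol triflate 9 (not isolated)
Conditions: (CF3SO2)2O (1.5 equiv), 2,6-di-tert-butyl-4-methylpyridine (2 equiv), CH2Cl2, 0 °C → rt; then n-Bu4NCl (5 equiv), (CF3)2CHOH, 40 °C
Reagents that add atoms: trifluoromethanesulfonic anhydride, O=S(=O)(OS(=O)(=O)C(F)(F)F)C(F)(F)F (triflyl group in 9 only); tetrabutylammonium chloride, CCCC[N+](CCCC)(CCCC)CCCC.[Cl-] (Cl in 10)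
Why: Proposed new method: the crude enol triflate (either geometry) ionises in hexafluoroisopropanol by unimolecular vinylic substitution to a linear α-aryl vinyl cation stabilised by the ortho-siloxy arene, and chloride attacks in the plane of the C9 substituents from the less hindered C8 side (equatorial H) rather than the C10 side (C1 methylene), which forms the C–Cl bond and sets the E geometry stereoconvergently under kinetic control because the vinyl chloride does not re-ionise; the closest known reaction type is solvolytic halide exchange of α-anisylvinyl halides and triflates through vinyl cations, not yet used as a preparative, geometry-setting triflate-to-chloride exchange on a tetrasubstituted exocyclic enol triflate.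

**Step 6**
Reactants: 10 (E)-vinyl chloride silyl ether
Product: 12 2-[(E)-chloro[(2S,4aS,8aS)-2,5,5,8a-tetramethyloctahydronaphthalen-1(2H)-ylidene]methyl]-6-methoxycyclohexa-2,5-diene-1,4-dione (target), via free phenol 11 (not isolated)
Conditions: n-Bu4NF, AcOH, THF, 0 °C; then Co(salen) [Co(C16H14N2O2), divalent cobalt] (10 mol %), O2 (1 atm), DMF, rt
Reagents that add atoms: dioxygen, O=O
Why: Fluoride desilylation then Co(salen)-catalysed aerobic phenol oxidation (the aerobic counterpart of the Teuber oxidation) places the final oxygen on the only free para carbon of the 2,6-disubstituted phenol and gives the 2-methoxy-6-alkenyl-1,4-benzoquinone; the tetrasubstituted chloroalkene and the three stereocentres are not touched.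

**Compound list**
1 | (+)-sclareolide, (3aR,5aS,9aS,9bR)-3a,6,6,9a-tetramethyldecahydronaphtho[2,1-b]furan-2(1H)-one | O=C1C[C@H]2[C@](C)(O1)CC[C@H]3C(C)(C)CCC[C@]23C | starting material
2 | (8αH)-homodrimanic acid, 2-[(1S,2S,4aS,8aR)-2,5,5,8a-tetramethyldecahydronaphthalen-1-yl]acetic acid (5α-H, 8β-CH3, 9α-H, 10β-CH3) | OC(=O)C[C@H]1[C@@H](C)CC[C@H]2C(C)(C)CCC[C@]12C | intermediate
3 | 2-bromo-6-methoxyphenol (6-bromoguaiacol) | COc1cccc(Br)c1O | starting material
4 | (2-bromo-6-methoxyphenoxy)triisopropylsilane | COc1cccc(Br)c1O[Si](C(C)C)(C(C)C)C(C)C | intermediate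
5 | disilyl ketene acetal of 2: 1,1-bis(trimethylsilyloxy)ethene carrying the decalin unit of 2 on C11 (not isolated) | C[Si](C)(C)OC(O[Si](C)(C)C)=C[C@H]1[C@@H](C)CC[C@H]2C(C)(C)CCC[C@]12C | intermediate
6 | trimethylsilyl ester of 7 (C11 epimer mixture; not isolated) | C[Si](C)(C)OC(=O)C(c1cccc(OC)c1O[Si](C(C)C)(C(C)C)C(C)C)[C@H]2[C@@H](C)CC[C@H]3C(C)(C)CCC[C@]23C | intermediate
7 | 2-[3-methoxy-2-(triisopropylsilyloxy)phenyl]-2-[decalin unit of 2]acetic acid (aryl on C11; C11 epimer mixture; 5α-H, 8β-CH3, 9α-H, 10β-CH3) | OC(=O)C(c1cccc(OC)c1O[Si](C(C)C)(C(C)C)C(C)C)[C@H]2[C@@H](C)CC[C@H]3C(C)(C)CCC[C@]23C | intermediate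
8 | [3-methoxy-2-(triisopropylsilyloxy)phenyl][(1S,2S,4aS,8aS)-2,5,5,8a-tetramethyldecahydronaphthalen-1-yl]methanone | O=C(c1cccc(OC)c1O[Si](C(C)C)(C(C)C)C(C)C)[C@H]2[C@@H](C)CC[C@H]3C(C)(C)CCC[C@]23C | intermediate
9 | [3-methoxy-2-(triisopropylsilyloxy)phenyl][(2S,4aS,8aS)-2,5,5,8a-tetramethyloctahydronaphthalen-1(2H)-ylidene]methyl trifluoromethanesulfonate (E/Z mixture; not isolated) | O=S(=O)(OC(c1cccc(OC)c1O[Si](C(C)C)(C(C)C)C(C)C)=C2[C@@H](C)CC[C@H]3C(C)(C)CCC[C@]23C)C(F)(F)F | intermediate
10 | triisopropyl{2-[(E)-chloro[(2S,4aS,8aS)-2,5,5,8a-tetramethyloctahydronaphthalen-1(2H)-ylidene]methyl]-6-methoxyphenoxy}silane (Cl syn to C8, aryl syn to C10) | COc1cccc(/C(Cl)=C2/[C@@H](C)CC[C@H]3C(C)(C)CCC[C@]23C)c1O[Si](C(C)C)(C(C)C)C(C)C | intermediate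
11 | 2-[(E)-chloro[(2S,4aS,8aS)-2,5,5,8a-tetramethyloctahydronaphthalen-1(2H)-ylidene]methyl]-6-methoxyphenol (not isolated) | COc1cccc(/C(Cl)=C2/[C@@H](C)CC[C@H]3C(C)(C)CCC[C@]23C)c1O | intermediate
12 | 2-[(E)-chloro[(2S,4aS,8aS)-2,5,5,8a-tetramethyloctahydronaphthalen-1(2H)-ylidene]methyl]-6-methoxycyclohexa-2,5-diene-1,4-dione (CNP0249629.1) | COC1=CC(=O)C=C(/C(Cl)=C2/[C@@H](C)CC[C@H]3C(C)(C)CCC[C@]23C)C1=O | target

**Totals**
Total step count: 6. Longest linear sequence: 5 (steps 1, 3, 4, 5, 6).

**Steps most likely to fail, with fallbacks**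

Step 1 (proposed new method). The C8 cation could be recaptured as the cis-lactone, rearrange, or be reduced with poor facial control. The fallback uses known chemistry, sets out from 1 and comes back at 2. Lactone 1 is opened with H2SO4 in MeOH at rt to the known mixture of the exocyclic-alkene methyl ester F1, the ring-B trisubstituted-alkene (C7=C8) methyl ester F2 and the tetrasubstituted-alkene (C8=C9) methyl ester F3. Heterogeneous hydrogenation of the mixture (H2, 4 atm, PtO2, AcOH) delivers hydrogen from the α face and converges on the saturated 8β-methyl methyl ester F4; F3 reacts slowest and can be removed on AgNO3-impregnated silica if it persists. Saponification (KOH, aq. EtOH, reflux) then gives 2.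

Step 5 (proposed new method). Ionisation could be slow, the cation could be trapped by solvent, or the C8/C10 side discrimination could be modest. The fallback uses known chemistry, sets out from 8 and comes back at 10. Ketone 8 is deoxychlorinated directly with preformed (PhO)3PCl2 and Et3N in CH2Cl2 (−30 °C → rt), the known conversion of enolisable ketones into vinyl chlorides through a chlorophosphonium adduct and elimination, with no vinyl cation involved. This gives 10 together with the (Z)-chloroalkene isomer F7, which is separated on AgNO3-impregnated silica or by HPLC.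

Step 3. The β-branched ketene acetal and the ortho-siloxy aryl bromide are both hindered partners for the palladium-catalysed arylation. The fallback sets out from 2 (with 4) and comes back at 8, bypassing 7. Acid 2 is converted into the N-acyloxyphthalimide ester F5 (N-hydroxyphthalimide, N,N′-diisopropylcarbodiimide, DMAP, CH2Cl2). Nickel-catalysed reductive decarboxylative arylation with 4 (NiBr2(dme), divalent nickel, 4,4′-di-tert-butyl-2,2′-bipyridine, Zn, DMA, rt) gives the C11-methylene arene F6. Benzylic oxidation of the alkoxy-activated methylene (DDQ, wet CH2Cl2; alternatively CrO3/3,5-dimethylpyrazole) then gives ketone 8.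

**Further compounds**
F1 | step 1 | methyl 2-[(1S,4aS,8aS)-5,5,8a-trimethyl-2-methylidenedecahydronaphthalen-1-yl]acetate (exocyclic C8=CH2 alkene; 9α-H) | COC(=O)C[C@H]1C(=C)CC[C@H]2C(C)(C)CCC[C@]12C
F2 | step 1 | methyl 2-[(1S,4aS,8aS)-2,5,5,8a-tetramethyl-1,4,4a,5,6,7,8,8a-octahydronaphthalen-1-yl]acetate (C7=C8 alkene; 9α-H) | COC(=O)C[C@H]1C(C)=CC[C@H]2C(C)(C)CCC[C@]12C
F3 | step 1 | methyl 2-[(4aS,8aS)-2,5,5,8a-tetramethyl-3,4,4a,5,6,7,8,8a-octahydronaphthalen-1-yl]acetate (C8=C9 alkene) | COC(=O)CC1=C(C)CC[C@H]2C(C)(C)CCC[C@]12C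
F4 | step 1 | methyl ester of 2, methyl 2-[(1S,2S,4aS,8aR)-2,5,5,8a-tetramethyldecahydronaphthalen-1-yl]acetate | COC(=O)C[C@H]1[C@@H](C)CC[C@H]2C(C)(C)CCC[C@]12C
F5 | step 3 | 1,3-dioxoisoindolin-2-yl ester of 2 (N-acyloxyphthalimide) | O=C(C[C@H]1[C@@H](C)CC[C@H]2C(C)(C)CCC[C@]12C)ON3C(=O)c4ccccc4C3=O
F6 | step 3 | triisopropyl{2-methoxy-6-[(decalin unit of 2)methyl]phenoxy}silane (aryl–C11H2–C9; 8β-CH3, 9α-H) | COc1cccc(C[C@H]2[C@@H](C)CC[C@H]3C(C)(C)CCC[C@]23C)c1O[Si](C(C)C)(C(C)C)C(C)C
F7 | step 5 | (Z) isomer of 10 (Cl syn to C10, aryl syn to C8) | COc1cccc(/C(Cl)=C2\[C@@H](C)CC[C@H]3C(C)(C)CCC[C@]23C)c1O[Si](C(C)C)(C(C)C)C(C)C
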